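Ring A of the tetralone (C4a, C5, C6, C7, C8, C8a) is a hydroquinone whose oxygens sit para at C5 and C8, the pattern a Dötz benzannulation writes. Everything rests on cutting C7–C8, C5–C6 and C4a–C5. In one operation a pentacarbonylchromium methoxycarbene (carbene carbon = C8), ethynyltrimethylsilane (C7, C6) and one CO ligand (C5) close ring A onto the C4a=C8a bond. The precursor is a cyclohexenyl carbene complex that already carries that alkene, the C1 ketone as an ethylene ketal and the C4 stereocentre with its naphthyl group, the naphthol being masked as an isopropyl ether. Only O8 emerges methylated, peri to C1=O, which allows chelation-controlled release.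

Key step: step 11

Numbering: tetralone numbers (C1 carbonyl, C2, C3, C4 stereocentre, C4a, C5–C8, C8a) are used for the corresponding atoms in all intermediates. Naphthyl atoms are primed, with C1' on C4. Ar = 4-isopropoxy-8-methoxynaphthalen-1-yl. The target is 4R. The same spatial arrangement is S in 8–12 and 14–16, because C1' outranks C4a until C5 carries oxygen.

Assumption: the (R,R)-amide is taken to give the S enol ether, as it does with 4-tert-butylcyclohexanone. If the chiral assay shows the opposite sense, the equally available (S,S)-amine is used.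

Step 1
Reactants: 1 5-methoxynaphthalen-1-ol
Product: 2 4-bromo-5-methoxynaphthalen-1-ol
Conditions: NBS (1.0 equiv), MeCN, −20 to 0 °C, dark
Reagents that add atoms: N-bromosuccinimide, O=C1CCC(=O)N1Br
Why: Electrophilic aromatic bromination, in which the free hydroxyl makes its own ring the more nucleophilic one and NBS in polar MeCN favours the α-position para to OH, the carbon peri to OMe that becomes C1'.

Step 2
Reactants: 2 4-bromo-5-methoxynaphthalen-1-ol
Product: 3 4-bromo-1-isopropoxy-5-methoxynaphthalene (ArBr)
Conditions: 2-bromopropane, K2CO3, DMF, 60 °C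
Reagents that add atoms: 2-bromopropane, CC(C)Br
Why: Williamson ether synthesis; the isopropyl ether survives the hydrogenation of step 4 and both organolithium steps, has no benzylic C–H, and is cleaved by BCl3 in step 13 while aryl methyl ethers stay.

Step 3
Reactants: 3 4-bromo-1-isopropoxy-5-methoxynaphthalene; 4 2-(1,4-dioxaspiro[4.5]dec-7-en-8-yl)-4,4,5,5-tetramethyl-1,3,2-dioxaborolane
Product: 5 8-Ar-1,4-dioxaspiro[4.5]dec-7-ene
Conditions: Pd(OAc)2 (2 mol %), SPhos (4 mol %), K3PO4, toluene/H2O, 90 °C
Reagents that add atoms: none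
Why: Suzuki–Miyaura coupling with a bulky electron-rich biarylphosphine suited to a peri-hindered, electron-rich aryl bromide, which forms C4–C1' without a basic aryllithium or a dehydration step.

Step 4
Reactants: 5 8-Ar-1,4-dioxaspiro[4.5]dec-7-ene
Product: 6 8-Ar-1,4-dioxaspiro[4.5]decane
Conditions: H2 (3 atm), 10% Pd/C, EtOAc/EtOH, rt
Reagents that add atoms: none
Why: Heterogeneous catalytic hydrogenation of a trisubstituted styrene-type alkene; the ketal, both aryl ethers and the naphthalene are inert under these conditions, and the product is achiral.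

Step 5
Reactants: 6 8-Ar-1,4-dioxaspiro[4.5]decane
Product: 7 4-Ar-cyclohexan-1-one
Conditions: 2 M HCl, THF, rt
Reagents that add atoms: water, O
Why: Acid-catalysed ketal hydrolysis that frees the prochiral ketone and does not affect the aryl alkyl ethers.

Step 6
Reactants: 7 4-Ar-cyclohexan-1-one
Product: 9 {[(4S)-4-Ar-cyclohex-1-en-1-yl]oxy}trimethylsilane, via lithium enolate 8 (not isolated)
Conditions: (R,R)-bis(1-phenylethyl)amine·HCl (1.2 equiv), n-BuLi (2.4 equiv), THF, −78 to 0 °C; then −100 °C, TMSCl (5 equiv), slow addition of 7; Et3N, aq. NaHCO3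
Reagents that add atoms: chlorotrimethylsilane, C[Si](C)(C)Cl
Why: Enantioselective deprotonation (chiral lithium amide desymmetrisation): with Ar locked equatorial, the twofold-symmetric amide, as its LiCl mixed aggregate, removes one of the two enantiotopic axial α-hydrogens and TMSCl traps the enolate at once, which sets C4 as S, the arrangement of the 4R target.

Step 7
Reactants: 9 {[(4S)-4-Ar-cyclohex-1-en-1-yl]oxy}trimethylsilane
Product: 10 (4S)-4-Ar-cyclohex-2-en-1-one
Conditions: Pd(OAc)2 (1.05 equiv), MeCN, rt
Reagents that add atoms: none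
Why: Saegusa–Ito oxidation, in which divalent palladium binds the enolate at C8a and β-hydride loss from C4a gives the C4a=C8a enone in a nearly neutral medium that leaves C4–H alone.

Step 8
Reactants: 10 (4S)-4-Ar-cyclohex-2-en-1-one
Product: 11 (4S)-2-iodo-4-Ar-cyclohex-2-en-1-one
Conditions: I2 (2 equiv), pyridine/CH2Cl2, 0 °C to rt; aq. Na2S2O3; recrystallisation
Reagents that add atoms: iodine, II
Why: Baylis–Hillman-type α-iodination (reversible pyridine addition at C4a, iodination at C8a, loss of pyridine), a nucleophile-triggered path that spares the dialkoxynaphthalene, which Br2 would attack first; recrystallisation here is meant to raise the enantiomeric purity.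

Step 9
Reactants: 11 (4S)-2-iodo-4-Ar-cyclohex-2-en-1-one
Product: 12 (8S)-6-iodo-8-Ar-1,4-dioxaspiro[4.5]dec-6-ene
Conditions: TMSOCH2CH2OTMS (3 equiv), TMSOTf (10 mol %), CH2Cl2, −78 to −20 °C; pyridine quench
Reagents that add atoms: 1,2-bis(trimethylsilyloxy)ethane, C[Si](C)(C)OCCO[Si](C)(C)C
Why: Noyori ketalisation under aprotic low-temperature conditions protects enones without moving the double bond, so no dienol forms and C4 keeps its configuration, and it delivers the standard 2-haloenone ketal precursor of an α-ketovinyl anion.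

Step 10
Reactants: 12 (8S)-6-iodo-8-Ar-1,4-dioxaspiro[4.5]dec-6-ene; 13 hexacarbonylchromium Cr(CO)6
Product: 16 pentacarbonyl{methoxy[(8S)-8-Ar-1,4-dioxaspiro[4.5]dec-6-en-6-yl]methylidene}chromium, via vinyllithium 14 (not isolated), via lithium acylchromate 15 (not isolated)
Conditions: t-BuLi (2.0 equiv), Et2O, −78 °C; cannulation onto Cr(CO)6 in Et2O, 0 °C to rt; evaporation; MeOTf, CH2Cl2, 0 °C to rt
Reagents that add atoms: methyl trifluoromethanesulfonate, COS(=O)(=O)C(F)(F)F
Why: Fischer carbene synthesis, in which iodine–lithium exchange at −78 °C outruns deprotonation, the vinyllithium (unable to expel the ketal oxygen, since that would need a six-membered allene) adds to a CO ligand, and the hard methylating agent alkylates the acylate oxygen.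

Step 11
Reactants: 16 pentacarbonyl{methoxy[(8S)-8-Ar-1,4-dioxaspiro[4.5]dec-6-en-6-yl]methylidene}chromium; 17 ethynyltrimethylsilane
Product: 19 (4R)-4-Ar-5-hydroxy-8-methoxy-6-(trimethylsilyl)-3,4-dihydronaphthalen-1(2H)-one ethylene ketal, via arene-Cr(CO)3 complex 18 (not isolated)
Conditions: 17 (2.5 equiv), THF (0.05 M), 50 °C, sealed tube, Ar; then air, Et2O, rt
Reagents that add atoms: none
Why: Thermal loss of one cis CO from the zerovalent chromium of 16 opens a site (held meanwhile by THF or a ketal oxygen) for 17, which inserts into the Cr=C8 bond with its unsubstituted carbon (C7–C8) to give a vinylcarbene, and CO insertion at the silyl-bearing carbon (C5–C6) then gives a chromium-bound dienylketene. Ring A closes by thermal disrotatory 6π-electrocyclisation of that dienylketene (C4a–C5), and the cyclohexa-2,4-dienone formed gives up its C4a hydrogen by tautomerisation to the phenol, first held on Cr(CO)3 and freed by air. This is the Dötz benzannulation of an alkenyl(alkoxy)carbene complex with a terminal alkyne, silylacetylenes being the established stand-in for acetylene itself. No stereocentre is created: C4 only changes its descriptor from S to R because C4a gains priority, and the neutral medium at 50 °C leaves its allylic, benzylic C–H alone. The selectivity needed is for the six-membered phenol over cyclobutenone, five-membered-ring or arrested silylketene products, and it is secured by the alkenyl rather than aryl carbene, by the C4a=C8a bond held in the ring next to the carbene carbon, and by the weakly coordinating ether solvent at moderate dilution. Alkyne orientation (silicon next to the new OH on steric grounds) does not matter, since silicon on carbon, or on oxygen after a 1,3-shift, is removed in step 12.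

Step 12
Reactants: 19 (4R)-4-Ar-5-hydroxy-8-methoxy-6-(trimethylsilyl)-3,4-dihydronaphthalen-1(2H)-one ethylene ketal
Product: 21 (4R)-4-Ar-5-hydroxy-8-methoxy-3,4-dihydronaphthalen-1(2H)-one, via desilylated ketal 20 (not isolated)
Conditions: TFA (10 equiv), CH2Cl2, 0 °C; then H2O/THF added, rt
Reagents that add atoms: water, O
Why: ipso-Protodesilylation, strongly accelerated by the ortho hydroxyl, followed by hydrolysis of the electron-rich benzylic ketal; the short, cold acid exposure should leave the C4–C1' bond, C4 and the isopropyl ether untouched.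

Step 13
Reactants: 21 (4R)-4-Ar-5-hydroxy-8-methoxy-3,4-dihydronaphthalen-1(2H)-one
Product: 22 (4R)-5,8-dihydroxy-4-(4-hydroxy-8-methoxynaphthalen-1-yl)-3,4-dihydronaphthalen-1(2H)-one
Conditions: BCl3 (5 equiv, 1 M in CH2Cl2), CH2Cl2, −78 to 0 °C; degassed H2O quench
Reagents that add atoms: none
Why: Lewis-acid ether cleavage, in which BCl3 chelated between C1=O and O8 removes that methyl group and the secondary isopropyl ether ionises readily, whereas the unchelated methyl ether at C8' is not cleaved at or below 0 °C and C4 takes no part.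

Compound list
1 | 5-methoxynaphthalen-1-ol | COc1cccc2c(O)cccc12 | starting material
2 | 4-bromo-5-methoxynaphthalen-1-ol | COc1cccc2c(O)ccc(Br)c12 | intermediate
3 | 4-bromo-1-isopropoxy-5-methoxynaphthalene | COc1cccc2c(OC(C)C)ccc(Br)c12 | intermediate
4 | 2-(1,4-dioxaspiro[4.5]dec-7-en-8-yl)-4,4,5,5-tetramethyl-1,3,2-dioxaborolane | CC1(C)OB(OC1(C)C)C1=CCC2(CC1)OCCO2 | starting material
5 | 8-(4-isopropoxy-8-methoxynaphthalen-1-yl)-1,4-dioxaspiro[4.5]dec-7-ene | COc1cccc2c(OC(C)C)ccc(C3=CCC4(CC3)OCCO4)c12 | intermediate
6 | 8-(4-isopropoxy-8-methoxynaphthalen-1-yl)-1,4-dioxaspiro[4.5]decane | COc1cccc2c(OC(C)C)ccc(C3CCC4(CC3)OCCO4)c12 | intermediate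
7 | 4-(4-isopropoxy-8-methoxynaphthalen-1-yl)cyclohexan-1-one | COc1cccc2c(OC(C)C)ccc(C3CCC(=O)CC3)c12 | intermediate
8 | lithium (4S)-4-(4-isopropoxy-8-methoxynaphthalen-1-yl)cyclohex-1-en-1-olate | COc1cccc2c(OC(C)C)ccc([C@H]3CCC(O[Li])=CC3)c12 | intermediate
9 | {[(4S)-4-(4-isopropoxy-8-methoxynaphthalen-1-yl)cyclohex-1-en-1-yl]oxy}trimethylsilane | COc1cccc2c(OC(C)C)ccc([C@H]3CCC(O[Si](C)(C)C)=CC3)c12 | intermediate
10 | (4S)-4-(4-isopropoxy-8-methoxynaphthalen-1-yl)cyclohex-2-en-1-one | COc1cccc2c(OC(C)C)ccc([C@H]3CCC(=O)C=C3)c12 | intermediate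
11 | (4S)-2-iodo-4-(4-isopropoxy-8-methoxynaphthalen-1-yl)cyclohex-2-en-1-one | COc1cccc2c(OC(C)C)ccc([C@H]3CCC(=O)C(I)=C3)c12 | intermediate
12 | (8S)-6-iodo-8-(4-isopropoxy-8-methoxynaphthalen-1-yl)-1,4-dioxaspiro[4.5]dec-6-ene | COc1cccc2c(OC(C)C)ccc([C@H]3CCC4(OCCO4)C(I)=C3)c12 | intermediate
13 | hexacarbonylchromium | O=C=[Cr](=C=O)(=C=O)(=C=O)(=C=O)=C=O | starting material
14 | [(8S)-8-(4-isopropoxy-8-methoxynaphthalen-1-yl)-1,4-dioxaspiro[4.5]dec-6-en-6-yl]lithium | COc1cccc2c(OC(C)C)ccc([C@H]3CCC4(OCCO4)C([Li])=C3)c12 | intermediate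
15 | lithium pentacarbonyl acylchromate from 14 and 13 | COc1cccc2c(OC(C)C)ccc([C@H]3CCC4(OCCO4)C(C([O-])=[Cr](=C=O)(=C=O)(=C=O)(=C=O)=C=O)=C3)c12.[Li+] | intermediate
16 | pentacarbonyl{methoxy[(8S)-8-(4-isopropoxy-8-methoxynaphthalen-1-yl)-1,4-dioxaspiro[4.5]dec-6-en-6-yl]methylidene}chromium | COc1cccc2c(OC(C)C)ccc([C@H]3CCC4(OCCO4)C(C(OC)=[Cr](=C=O)(=C=O)(=C=O)(=C=O)=C=O)=C3)c12 | intermediate
17 | ethynyltrimethylsilane | C#C[Si](C)(C)C | starting material
18 | tricarbonylchromium η6-complex of 19 at ring A (metal fragment written as a separate component) | COc1cccc2c(OC(C)C)ccc([C@H]3CCC4(OCCO4)c4c(OC)cc([Si](C)(C)C)c(O)c43)c12.O=C=[Cr](=C=O)=C=O | intermediate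
19 | (4R)-5-hydroxy-4-(4-isopropoxy-8-methoxynaphthalen-1-yl)-8-methoxy-6-(trimethylsilyl)-3,4-dihydronaphthalen-1(2H)-one ethylene ketal | COc1cccc2c(OC(C)C)ccc([C@H]3CCC4(OCCO4)c4c(OC)cc([Si](C)(C)C)c(O)c43)c12 | intermediate
20 | (4R)-5-hydroxy-4-(4-isopropoxy-8-methoxynaphthalen-1-yl)-8-methoxy-3,4-dihydronaphthalen-1(2H)-one ethylene ketal | COc1cccc2c(OC(C)C)ccc([C@H]3CCC4(OCCO4)c4c(OC)ccc(O)c43)c12 | intermediate
21 | (4R)-5-hydroxy-4-(4-isopropoxy-8-methoxynaphthalen-1-yl)-8-methoxy-3,4-dihydronaphthalen-1(2H)-one | COc1cccc2c(OC(C)C)ccc([C@H]3CCC(=O)c4c(OC)ccc(O)c43)c12 | intermediate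
22 | (4R)-5,8-dihydroxy-4-(4-hydroxy-8-methoxynaphthalen-1-yl)-3,4-dihydronaphthalen-1(2H)-one | COc1cccc2c(O)ccc([C@H]3CCC(=O)c4c(O)ccc(O)c43)c12 | target

Total step count: 13. Longest linear sequence: 13 steps (1 to 22).

Steps most likely to fail

Step 11.
- **What may go wrong:** After alkyne insertion the vinylketene stage may leak into four-membered ring closure, or rest as a silicon-stabilised ketene instead of undergoing the 6π closure. Crowding by the ketal and the C4 aryl group may slow that closure further.
- **Fallback:** Carbonylation and ring closure are separated.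
  - Setting out from 16 and 17, the reaction is run in MeCN at 45 °C, a donor solvent known to steer chromium vinylketenes towards cyclobutenones.
  - After demetallation in air, 4-methoxy-4-[(8S)-8-Ar-1,4-dioxaspiro[4.5]dec-6-en-6-yl]-2-(trimethylsilyl)cyclobut-2-en-1-one F1 is isolated. Either configuration at the new quaternary carbon serves.
  - Heating in toluene at 110 °C (Moore-type rearrangement) opens the four-membered ring by conrotation with the methoxy group turning outward and the cyclohexenyl group inward.
  - The metal-free dienylketene closes by 6π-electrocyclisation and tautomerises, coming back to the route at 19.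

Step 10.
- **What may go wrong:** Proton transfer from the allylic, benzylic C4–H to the vinyllithium may occur during the warm-up that poorly soluble Cr(CO)6 requires. This would cost material and erode the configuration. Attack of the hindered vinyllithium on CO may also be slow.
- **Fallback:** The acylchromate is built from an acyl electrophile and a chromium nucleophile, so no strongly basic carbanion is present.
  - Setting out from 12, hydroxycarbonylation (Pd(OAc)2, PPh3, CO 1 atm, K2CO3, DMF/H2O, 60 °C, work-up at pH 5) gives (8S)-8-Ar-1,4-dioxaspiro[4.5]dec-6-ene-6-carboxylic acid F2.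
  - 1-Chloro-N,N,2-trimethylprop-1-en-1-amine in CH2Cl2 converts it under neutral conditions into (8S)-8-Ar-1,4-dioxaspiro[4.5]dec-6-ene-6-carbonyl chloride F3.
  - In a second flask 13 is reduced with potassium graphite KC8 in THF to dipotassium pentacarbonylchromate F4.
  - This attacks the acid chloride at −78 °C to give the potassium acylchromate F5.
  - MeOTf methylates it on oxygen, coming back to the route at 16.

Step 6.
- **What may go wrong:** Discrimination between the two enantiotopic axial hydrogens may be incomplete, and partial equilibration of the enolate before silylation would leave the material short of a single enantiomer.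
- **Fallback:** Resolution with recycling replaces asymmetric induction.
  - Setting out from 7, soft enolisation (TMSOTf, Et3N, CH2Cl2, 0 °C) gives racemic [(4-Ar-cyclohex-1-en-1-yl)oxy]trimethylsilane F6.
  - Pd(OAc)2 in MeCN gives racemic 4-Ar-cyclohex-2-en-1-one F7.
  - Preparative supercritical-fluid chromatography on a chiral polysaccharide phase separates the enantiomers.
  - The S enantiomer is 10, where the route is rejoined.
  - (4R)-4-Ar-cyclohex-2-en-1-one F8 is hydrogenated (H2, Pd/C) back to achiral 7 for another pass.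

Further compounds
F1 | step 11 | 4-methoxy-4-[(8S)-8-(4-isopropoxy-8-methoxynaphthalen-1-yl)-1,4-dioxaspiro[4.5]dec-6-en-6-yl]-2-(trimethylsilyl)cyclobut-2-en-1-one | COc1cccc2c(OC(C)C)ccc([C@H]3CCC4(OCCO4)C(C4(OC)C=C([Si](C)(C)C)C4=O)=C3)c12
F2 | step 10 | (8S)-8-(4-isopropoxy-8-methoxynaphthalen-1-yl)-1,4-dioxaspiro[4.5]dec-6-ene-6-carboxylic acid | COc1cccc2c(OC(C)C)ccc([C@H]3CCC4(OCCO4)C(C(=O)O)=C3)c12
F3 | step 10 | (8S)-8-(4-isopropoxy-8-methoxynaphthalen-1-yl)-1,4-dioxaspiro[4.5]dec-6-ene-6-carbonyl chloride | COc1cccc2c(OC(C)C)ccc([C@H]3CCC4(OCCO4)C(C(=O)Cl)=C3)c12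
F4 | step 10 | dipotassium pentacarbonylchromate K2Cr(CO)5 | [K+].[K+].O=C=[Cr-2](=C=O)(=C=O)(=C=O)=C=O
F5 | step 10 | potassium pentacarbonyl acylchromate from F3 and F4 | COc1cccc2c(OC(C)C)ccc([C@H]3CCC4(OCCO4)C(C([O-])=[Cr](=C=O)(=C=O)(=C=O)(=C=O)=C=O)=C3)c12.[K+]
F6 | step 6 | racemic {[4-(4-isopropoxy-8-methoxynaphthalen-1-yl)cyclohex-1-en-1-yl]oxy}trimethylsilane | COc1cccc2c(OC(C)C)ccc(C3CCC(O[Si](C)(C)C)=CC3)c12
F7 | step 6 | racemic 4-(4-isopropoxy-8-methoxynaphthalen-1-yl)cyclohex-2-en-1-one | COc1cccc2c(OC(C)C)ccc(C3CCC(=O)C=C3)c12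
F8 | step 6 | (4R)-4-(4-isopropoxy-8-methoxynaphthalen-1-yl)cyclohex-2-en-1-one | COc1cccc2c(OC(C)C)ccc([C@@H]3CCC(=O)C=C3)c12
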